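**Plan**

- Numbering (tetralin): C1 carries the pendant dimethoxyphenyl ring C, C2 and C3 carry the methyls, C4 is the CH2, and C4a/C8a fuse the saturated ring B to the dimethoxybenzo ring A.
- Enabling feature: ring-B carbon C3 bears one exocyclic carbon and is bonded to stereogenic C2. The C3 methyl is traced back through CO2Me to a former ring carbonyl carbon, so the first cut is C2–C3, which reinserts that carbon between C2 and C3 and gives a benzo-fused seven-membered 2-diazo ketone.
- Further cuts: the C=N2 group (diazo transfer), C2–CH3 (enolate methylation), C1–aryl (asymmetric 1,4-addition to a benzocycloheptenone) and the two benzylic C–C bonds of the seven-membered ring (double alkylation of dimethyl 3-oxoglutarate).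
- Forward order: ring A is bought, the seven-membered ring is closed first, ring C is attached, the methyl and then the diazo group are installed, ring B arises by contraction, and the ester is reduced to the C3 methyl.
- Stereochemistry: C1 comes from the (R)-BINAP rhodium catalyst. C2 comes from methylation anti to the C1 aryl group and passes through the contraction with retention. C3 comes from thermodynamic equilibration of the ester.

Key step: step 7

Assumption: the (R)-BINAP rhodium catalyst is taken to attack the same enone face as in 2-cyclohexenone and 2-cycloheptenone, which corresponds to 5R here because the fused arene outranks the pendant aryl group; if the sense proved opposite, (S)-BINAP would be used.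

Benzo[7]annulene numbering is used for the seven-membered intermediates: C5 (aryl), C6 (methyl), C7 (C=O), C8 and C9 become tetralin C1, C2, the exocyclic carbon, C3 and C4.

**Step 1**
Reactants: 1 1,2-bis(bromomethyl)-4,5-dimethoxybenzene; 2 dimethyl 3-oxoglutarate
Product: 4 2,3-dimethoxy-5,6,8,9-tetrahydro-7H-benzo[7]annulen-7-one, via keto diester 3 (not isolated)
Conditions: Bu4NBr (cat.), aq NaHCO3, CH2Cl2, 40 °C; then KOH, EtOH/H2O, reflux; aq HCl
Reagents that add atoms: none
Why: Phase-transfer double C-alkylation of the two activated methylene groups of the 3-oxoglutarate by the bis(benzyl bromide) closes the seven-membered ring, and saponification with decarboxylation of the β-keto diester (acetoacetic-ester-type alkylation/decarboxylation) leaves the symmetric ketone.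

**Step 2**
Reactants: 4 2,3-dimethoxy-5,6,8,9-tetrahydro-7H-benzo[7]annulen-7-one
Product: 7 2,3-dimethoxy-8,9-dihydro-7H-benzo[7]annulen-7-one, via lithium enolate 5 (not isolated), via phenylselanyl ketone 6 (not isolated)
Conditions: LiN(iPr)2, THF, −78 °C; PhSeBr, −78 °C; then AcOH, 30% H2O2, 0 → 25 °C
Reagents that add atoms: none
Why: α-Selenation of the enolate followed by selenoxide syn-elimination can only use the benzylic hydrogen, and because the ketone is symmetric and one equivalent of selenium reagent is used, a single enone should form without further dehydrogenation to the benzotropone.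

**Step 3**
Reactants: 8 4-bromo-1,2-dimethoxybenzene
Product: 10 (3,4-dimethoxyphenyl)titanium triisopropoxide, via 3,4-dimethoxyphenyllithium 9 (not isolated)
Conditions: n-BuLi, THF, −78 °C; ClTi(OiPr)3, −78 → 20 °C; LiCl filtered off from hexane, used as a THF solution
Reagents that add atoms: chlorotitanium triisopropoxide, CC(C)O[Ti](Cl)(OC(C)C)OC(C)C
Why: Bromine–lithium exchange followed by transmetalation to tetravalent titanium is the standard preparation of aryltitanium triisopropoxides, and the methoxy groups are inert at −78 °C.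

**Step 4**
Reactants: 7 2,3-dimethoxy-8,9-dihydro-7H-benzo[7]annulen-7-one; 10 (3,4-dimethoxyphenyl)titanium triisopropoxide
Product: 12 (5R)-5-(3,4-dimethoxyphenyl)-2,3-dimethoxy-7-(trimethylsilyloxy)-8,9-dihydro-5H-benzo[7]annulene, via titanium enolate 11 (not isolated)
Conditions: [Rh(OH)((R)-binap)]2 (3 mol % Rh), THF, 20 °C; then LiOiPr, Me3SiCl, 20 °C
Reagents that add atoms: chlorotrimethylsilane, C[Si](C)(C)Cl
Why: In this aprotic aryltitanium variant of the Hayashi–Miyaura asymmetric 1,4-addition the aryl–rhodium species inserts the enone on the face selected by (R)-BINAP, which sets C5, and the enolate is kept on the aryl-bearing side as its titanium and then silicon derivative, so the C6=C7 position is fixed for the next step.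

**Step 5**
Reactants: 12 (5R)-5-(3,4-dimethoxyphenyl)-2,3-dimethoxy-7-(trimethylsilyloxy)-8,9-dihydro-5H-benzo[7]annulene
Product: 14 (5R,6S)-5-(3,4-dimethoxyphenyl)-2,3-dimethoxy-6-methyl-5,6,8,9-tetrahydro-7H-benzo[7]annulen-7-one, via lithium enolate 13 (not isolated)
Conditions: MeLi, THF, 0 °C; then MeI, THF/DMPU, −78 → 0 °C
Reagents that add atoms: iodomethane, CI
Why: MeLi cleaves the O–Si bond to the regiodefined lithium enolate (regiospecific enolate alkylation), and MeI should approach C6 anti to the neighbouring C5 aryl group, which sets the trans relationship by substrate control.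

**Step 6**
Reactants: 14 (5R,6S)-5-(3,4-dimethoxyphenyl)-2,3-dimethoxy-6-methyl-5,6,8,9-tetrahydro-7H-benzo[7]annulen-7-one
Product: 17 (5R,6S)-8-diazo-5-(3,4-dimethoxyphenyl)-2,3-dimethoxy-6-methyl-5,6,8,9-tetrahydro-7H-benzo[7]annulen-7-one, via kinetic lithium enolate 15 (not isolated), via trifluoroacetyl ketone 16 (not isolated)
Conditions: LiN(SiMe3)2, THF, −78 °C; CF3CO2CH2CF3, −78 °C; aq HCl work-up; then MsN3, Et3N, H2O (1 equiv), MeCN, 25 °C
Reagents that add atoms: methanesulfonyl azide, CS(=O)(=O)N=[N+]=[N-]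
Why: Kinetic deprotonation should occur at the unhindered C8 methylene and not at the tertiary C6, Claisen-type trifluoroacetylation activates that position, and Regitz-type deacylative diazo transfer installs N2 with loss of the trifluoroacetyl group under conditions that leave C5 and C6 untouched.

**Step 7**
Reactants: 17 (5R,6S)-8-diazo-5-(3,4-dimethoxyphenyl)-2,3-dimethoxy-6-methyl-5,6,8,9-tetrahydro-7H-benzo[7]annulen-7-one
Product: 20 methyl (2S,3S,4R)-4-(3,4-dimethoxyphenyl)-6,7-dimethoxy-3-methyl-1,2,3,4-tetrahydronaphthalene-2-carboxylate, via ketene 18 (not isolated), via ester epimer mixture 19 (not isolated)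
Conditions: hν (medium-pressure Hg lamp, Pyrex, λ > 300 nm), MeOH, 0 → 20 °C; then NaOMe (cat.), MeOH, 60 °C
Reagents that add atoms: methanol, CO
Why: Direct excitation of the cyclic 2-diazo ketone, whose C=O and C=N2 units are held s-Z by the ring, should expel N2 in concert with a 1,2-shift of the methyl-bearing carbon (tetralin C2) from the carbonyl carbon to the diazo carbon (tetralin C3), so that C2–C3 forms while the former carbonyl carbon leaves the ring as a ketene carbon that methanol captures as the methyl ester. The closest known reaction type is the photochemical Wolff ring contraction of 2-diazocycloalkanones to cycloalkanecarboxylates. Ring B is not closed by a cyclisation but arises from the seven-membered ring through this suprafacial 1,2-carbon shift, with ring A and C1 staying in place. C2 migrates with retention and C1 is untouched, while the new centre C3 is first set by protonation of the ester enol and then brought by NaOMe, under thermodynamic control, to the isomer with aryl, methyl and ester all equatorial, which is all-trans 20. The step needs the carbon shift to win over 1,2-hydrogen migration from benzylic C4 and over O–H insertion, which the locked s-Z geometry and metal-free direct photolysis favour, and it needs a single migrating group, which holds because C2 is the only carbon on the carbonyl besides the diazo carbon.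

**Step 8**
Reactants: 20 methyl (2S,3S,4R)-4-(3,4-dimethoxyphenyl)-6,7-dimethoxy-3-methyl-1,2,3,4-tetrahydronaphthalene-2-carboxylate
Product: 21 [(2S,3S,4R)-4-(3,4-dimethoxyphenyl)-6,7-dimethoxy-3-methyl-1,2,3,4-tetrahydronaphthalen-2-yl]methanol
Conditions: LiAlH4, THF, 0 °C; aq NaOH work-up
Reagents that add atoms: none
Why: Hydride reduction of the ester to the primary alcohol is fast at 0 °C and touches neither the aryl methyl ethers nor any stereocentre.

**Step 9**
Reactants: 21 [(2S,3S,4R)-4-(3,4-dimethoxyphenyl)-6,7-dimethoxy-3-methyl-1,2,3,4-tetrahydronaphthalen-2-yl]methanol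
Product: 22 [(2S,3S,4R)-4-(3,4-dimethoxyphenyl)-6,7-dimethoxy-3-methyl-1,2,3,4-tetrahydronaphthalen-2-yl]methyl 4-methylbenzenesulfonate
Conditions: TsCl, Et3N, DMAP (cat.), CH2Cl2, 0 → 25 °C
Reagents that add atoms: 4-methylbenzenesulfonyl chloride, Cc1ccc(cc1)S(Cl)(=O)=O
Why: O-Sulfonylation of the unhindered primary alcohol turns the oxygen into a leaving group without involving the adjacent stereocentres.

**Step 10**
Reactants: 22 [(2S,3S,4R)-4-(3,4-dimethoxyphenyl)-6,7-dimethoxy-3-methyl-1,2,3,4-tetrahydronaphthalen-2-yl]methyl 4-methylbenzenesulfonate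
Product: 23 (1R,2R,3S)-1-(3,4-dimethoxyphenyl)-6,7-dimethoxy-2,3-dimethyl-1,2,3,4-tetrahydronaphthalene
Conditions: LiBHEt3, THF, 0 → 25 °C
Reagents that add atoms: none
Why: SN2 displacement of the primary tosylate by hydride at the exocyclic carbon gives the C3 methyl group and cannot change the configuration at C1, C2 or C3.

**Compound list**

1 | 1,2-bis(bromomethyl)-4,5-dimethoxybenzene | COc1cc(CBr)c(CBr)cc1OC | starting material
2 | dimethyl 3-oxoglutarate (dimethyl 3-oxopentanedioate) | COC(=O)CC(=O)CC(=O)OC | starting material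
3 | dimethyl 2,3-dimethoxy-7-oxo-6,7,8,9-tetrahydro-5H-benzo[7]annulene-6,8-dicarboxylate (diastereomer and enol mixture) | COC(=O)C1Cc2cc(OC)c(OC)cc2CC(C(=O)OC)C1=O | intermediate (not isolated)
4 | 2,3-dimethoxy-5,6,8,9-tetrahydro-7H-benzo[7]annulen-7-one | O=C1CCc2cc(OC)c(OC)cc2CC1 | intermediate
5 | lithium enolate of 4 | [Li]OC1=CCc2cc(OC)c(OC)cc2CC1 | intermediate (not isolated)
6 | 2,3-dimethoxy-6-(phenylselanyl)-5,6,8,9-tetrahydro-7H-benzo[7]annulen-7-one (racemic) | O=C1CCc2cc(OC)c(OC)cc2CC1[Se]c1ccccc1 | intermediate (not isolated)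
7 | 2,3-dimethoxy-8,9-dihydro-7H-benzo[7]annulen-7-one (C5=C6 enone) | O=C1CCc2cc(OC)c(OC)cc2C=C1 | intermediate
8 | 4-bromo-1,2-dimethoxybenzene | COc1ccc(Br)cc1OC | starting material
9 | 3,4-dimethoxyphenyllithium | [Li]c1ccc(OC)c(OC)c1 | intermediate (not isolated)
10 | (3,4-dimethoxyphenyl)titanium triisopropoxide | COc1ccc([Ti](OC(C)C)(OC(C)C)OC(C)C)cc1OC | intermediate
11 | triisopropoxytitanium enolate of the (5R)-5-aryl ketone (O–Ti on C7, C6=C7) | COc1ccc([C@@H]2c3cc(OC)c(OC)cc3CCC(O[Ti](OC(C)C)(OC(C)C)OC(C)C)=C2)cc1OC | intermediate (not isolated)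
12 | (5R)-5-(3,4-dimethoxyphenyl)-2,3-dimethoxy-7-(trimethylsilyloxy)-8,9-dihydro-5H-benzo[7]annulene (C6=C7 silyl enol ether) | COc1ccc([C@@H]2c3cc(OC)c(OC)cc3CCC(O[Si](C)(C)C)=C2)cc1OC | intermediate
13 | lithium enolate from 12 (O–Li on C7, C6=C7) | COc1ccc([C@@H]2c3cc(OC)c(OC)cc3CCC(O[Li])=C2)cc1OC | intermediate (not isolated)
14 | (5R,6S)-5-(3,4-dimethoxyphenyl)-2,3-dimethoxy-6-methyl-5,6,8,9-tetrahydro-7H-benzo[7]annulen-7-one (trans) | COc1ccc([C@@H]2c3cc(OC)c(OC)cc3CCC(=O)[C@H]2C)cc1OC | intermediate
15 | kinetic lithium enolate of 14 (O–Li on C7, C7=C8) | COc1ccc([C@@H]2c3cc(OC)c(OC)cc3CC=C(O[Li])[C@H]2C)cc1OC | intermediate (not isolated)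
16 | (5R,6S)-5-(3,4-dimethoxyphenyl)-2,3-dimethoxy-6-methyl-8-(trifluoroacetyl)-5,6,8,9-tetrahydro-7H-benzo[7]annulen-7-one (enolised, C8 unassigned) | COc1ccc([C@@H]2c3cc(OC)c(OC)cc3CC(C(=O)C(F)(F)F)C(=O)[C@H]2C)cc1OC | intermediate (not isolated)
17 | (5R,6S)-8-diazo-5-(3,4-dimethoxyphenyl)-2,3-dimethoxy-6-methyl-5,6,8,9-tetrahydro-7H-benzo[7]annulen-7-one | COc1ccc([C@@H]2c3cc(OC)c(OC)cc3CC(=[N+]=[N-])C(=O)[C@H]2C)cc1OC | intermediate
18 | [(3S,4R)-4-(3,4-dimethoxyphenyl)-6,7-dimethoxy-3-methyl-3,4-dihydronaphthalen-2(1H)-ylidene]methanone (ketene) | COc1ccc([C@@H]2c3cc(OC)c(OC)cc3CC(=C=O)[C@H]2C)cc1OC | intermediate (not isolated)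
19 | methyl (3S,4R)-4-(3,4-dimethoxyphenyl)-6,7-dimethoxy-3-methyl-1,2,3,4-tetrahydronaphthalene-2-carboxylate (C2 epimer mixture) | COc1ccc([C@@H]2c3cc(OC)c(OC)cc3CC(C(=O)OC)[C@H]2C)cc1OC | intermediate (not isolated)
20 | methyl (2S,3S,4R)-4-(3,4-dimethoxyphenyl)-6,7-dimethoxy-3-methyl-1,2,3,4-tetrahydronaphthalene-2-carboxylate (all-trans) | COc1ccc([C@@H]2c3cc(OC)c(OC)cc3C[C@H](C(=O)OC)[C@H]2C)cc1OC | intermediate
21 | [(2S,3S,4R)-4-(3,4-dimethoxyphenyl)-6,7-dimethoxy-3-methyl-1,2,3,4-tetrahydronaphthalen-2-yl]methanol | COc1ccc([C@@H]2c3cc(OC)c(OC)cc3C[C@H](CO)[C@H]2C)cc1OC | intermediate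
22 | [(2S,3S,4R)-4-(3,4-dimethoxyphenyl)-6,7-dimethoxy-3-methyl-1,2,3,4-tetrahydronaphthalen-2-yl]methyl 4-methylbenzenesulfonate | COc1ccc([C@@H]2c3cc(OC)c(OC)cc3C[C@H](COS(=O)(=O)c3ccc(C)cc3)[C@H]2C)cc1OC | intermediate
23 | (1R,2R,3S)-1-(3,4-dimethoxyphenyl)-6,7-dimethoxy-2,3-dimethyl-1,2,3,4-tetrahydronaphthalene | COc1ccc([C@@H]2c3cc(OC)c(OC)cc3C[C@H](C)[C@H]2C)cc1OC | target

**Step count**

Total: 10 steps. Longest linear sequence: 9 steps (steps 1, 2 and 4 to 10 from compound 1); step 3 is a one-step branch that joins at step 4.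

**Steps most likely to fail**

Step 4. The arene-conjugated, β-aryl enone may insert slowly into the aryl–rhodium bond, the fused ring may erode facial discrimination, and the enolate position may scramble before silylation. The fallback sets out from enone 7 and takes its regiocontrol from a formyl group instead of enolate trapping. The aqueous Hayashi–Miyaura reaction of 7 with commercial 3,4-dimethoxyphenylboronic acid (COc1ccc(B(O)O)cc1OC), Rh(acac)(C2H4)2 and (R)-BINAP in dioxane/H2O at 100 °C should give (5R)-5-(3,4-dimethoxyphenyl)-2,3-dimethoxy-5,6,8,9-tetrahydro-7H-benzo[7]annulen-7-one F1. Claisen formylation (NaH, HCO2Et, THF) at the less hindered C8 should give (5R)-5-(3,4-dimethoxyphenyl)-8-(hydroxymethylene)-2,3-dimethoxy-5,6,8,9-tetrahydro-7H-benzo[7]annulen-7-one F2. Its dianion (2.2 equiv LiN(iPr)2, THF, −78 → 0 °C) is expected to take MeI at the remote α-carbon C6, anti to the aryl group, giving (5R,6S)-5-(3,4-dimethoxyphenyl)-8-(hydroxymethylene)-2,3-dimethoxy-6-methyl-5,6,8,9-tetrahydro-7H-benzo[7]annulen-7-one F3. Regitz deformylative diazo transfer (MsN3, Et3N, CH2Cl2) on F3 comes back to the route at diazo ketone 17, so steps 3 to 6 are bypassed.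

Step 7. The excited diazo ketone may be diverted into 1,2-hydrogen migration from the benzylic methylene or into O–H insertion instead of the 1,2-carbon shift, and the electron-rich rings may photodegrade. The fallback sets out from ketone 14 and forms the same C2–C3 bond thermally through a triazoline, without light or a carbene. Kinetic silylation (LiN(SiMe3)2, Me3SiCl, THF, −78 °C) should give (5R,6S)-5-(3,4-dimethoxyphenyl)-2,3-dimethoxy-6-methyl-7-(trimethylsilyloxy)-6,9-dihydro-5H-benzo[7]annulene F4. Heating F4 with tosyl azide in MeCN (sulfonyl azide ring contraction of silyl enol ethers: cycloaddition, N2 loss and the same 1,2-shift) should give, after hydrolysis of the silyl imidate, (3S,4R)-4-(3,4-dimethoxyphenyl)-6,7-dimethoxy-3-methyl-N-(4-methylbenzenesulfonyl)-1,2,3,4-tetrahydronaphthalene-2-carboxamide F5 as C2 epimers. N-Methylation (MeI, K2CO3, DMF) gives the activated (3S,4R)-4-(3,4-dimethoxyphenyl)-6,7-dimethoxy-N,3-dimethyl-N-(4-methylbenzenesulfonyl)-1,2,3,4-tetrahydronaphthalene-2-carboxamide F6. NaOMe in MeOH at 60 °C should then effect methanolysis and equilibration together, and the fallback comes back to the route at ester 20.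

Step 5. Proton exchange between product and enolate may cause positional scrambling and over-methylation, and the facial bias at the hindered carbon may be insufficient. The fallback sets out from silyl enol ether 12 and delivers the methyl carbon as a carbenoid instead of an electrophile. Furukawa-modified Simmons–Smith cyclopropanation (Et2Zn, CH2I2, CH2Cl2, 0 °C) on the face opposite the C5 aryl group should give the siloxycyclopropane (CH2 bridging C6 and C7 anti to the aryl group, OSiMe3 on C7, ketone numbering) F7. Ring opening of F7 with NaOH in MeOH cleaves the C7–CH2 bond and comes back to the route at trans ketone 14.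

**Further compounds**

F1 | step 4 | (5R)-5-(3,4-dimethoxyphenyl)-2,3-dimethoxy-5,6,8,9-tetrahydro-7H-benzo[7]annulen-7-one | COc1ccc([C@@H]2c3cc(OC)c(OC)cc3CCC(=O)C2)cc1OC
F2 | step 4 | (5R)-5-(3,4-dimethoxyphenyl)-8-(hydroxymethylene)-2,3-dimethoxy-5,6,8,9-tetrahydro-7H-benzo[7]annulen-7-one | COc1ccc([C@@H]2c3cc(OC)c(OC)cc3CC(=CO)C(=O)C2)cc1OC
F3 | step 4 | (5R,6S)-5-(3,4-dimethoxyphenyl)-8-(hydroxymethylene)-2,3-dimethoxy-6-methyl-5,6,8,9-tetrahydro-7H-benzo[7]annulen-7-one | COc1ccc([C@@H]2c3cc(OC)c(OC)cc3CC(=CO)C(=O)[C@H]2C)cc1OC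
F4 | step 7 | (5R,6S)-5-(3,4-dimethoxyphenyl)-2,3-dimethoxy-6-methyl-7-(trimethylsilyloxy)-6,9-dihydro-5H-benzo[7]annulene | COc1ccc([C@@H]2c3cc(OC)c(OC)cc3CC=C(O[Si](C)(C)C)[C@H]2C)cc1OC
F5 | step 7 | (3S,4R)-4-(3,4-dimethoxyphenyl)-6,7-dimethoxy-3-methyl-N-(4-methylbenzenesulfonyl)-1,2,3,4-tetrahydronaphthalene-2-carboxamide (C2 epimers) | COc1ccc([C@@H]2c3cc(OC)c(OC)cc3CC(C(=O)NS(=O)(=O)c3ccc(C)cc3)[C@H]2C)cc1OC
F6 | step 7 | (3S,4R)-4-(3,4-dimethoxyphenyl)-6,7-dimethoxy-N,3-dimethyl-N-(4-methylbenzenesulfonyl)-1,2,3,4-tetrahydronaphthalene-2-carboxamide (C2 epimers) | COc1ccc([C@@H]2c3cc(OC)c(OC)cc3CC(C(=O)N(C)S(=O)(=O)c3ccc(C)cc3)[C@H]2C)cc1OC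
F7 | step 5 | siloxycyclopropane from 12 (CH2 bridging C6 and C7 anti to the C5 aryl group, OSiMe3 on C7) | COc1ccc([C@@H]2c3cc(OC)c(OC)cc3CC[C@@]4(O[Si](C)(C)C)C[C@H]42)cc1OC
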